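## The problem

Target 21 is a 19-membered cyclophane in which four benzene rings are joined by two diaryl ether oxygens and two CH2CH2 bridges, the bridges running from ring A to ring C and from ring D to ring B. Ring A is a para-phenylene; ring B is a 5-alkyl-3-aryloxybenzene-1,2-diol bound through its ether oxygen to ring A; ring C is a second catechol of the same pattern, bound through its ether oxygen to ring D; ring D is a meta-phenylene. The compound has no stereocentre and the ring is taken to be conformationally mobile, so the difficulties are the placement of the oxygens, the making of the two diaryl ethers and the closure of the large ring. Rings B and C each carry three contiguous oxygens, one an aryl ether and two free hydroxyls; these must be told apart, and the air- and base-sensitive catechols must stay masked to the last step under conditions that spare the diaryl ethers. The ether on ring A lies para to a bridge carbon and can be made by nucleophilic aromatic substitution on a para-formyl fluoroarene. The ether on ring D lies meta to its bridge, where no activating group helps, and a hot copper-mediated etherification would compete for the halide that ring D needs for its bridge to ring B. The macrocycle has to be closed against entropy and oligomerisation, best by C–C bond formation in one of the flexible two-carbon bridges. The enabling feature is on ring C (C1 bears the bridge, C3 and C4 the hydroxyls, C5 the aryloxy group): C5 and C4 are neighbours and C4 is flanked on its other side by the oxygen on C3, which is the pattern produced when a 3-methoxyaryne takes an oxygen nucleophile at the carbon remote from OMe and an oxygen electrophile at the carbon next to it.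

## Retrosynthesis

**21 from 20.** The four catechol O–H bonds are traced back to the O–CH3 bonds of tetramethyl ether 20. Methyl is the one mask that passes Grignard, palladium, titanium and hydrogenation chemistry alike, and Lewis acid demethylation spares diaryl ethers. The forward step must cleave four aryl methyl ethers without oxidising the product.

**20 from 19 from 18.** The bridge between ring A and ring C is cut at its central C–C bond, first to stilbene 19 and then to dialdehyde 18. Closing the ring in a bridge rather than at an ether avoids activating ring D for substitution. A reductive coupling of two like aryl aldehydes needs no differentiation of the chain ends, which a Wittig closure would. Compound 18 is acyclic and made of two halves of equal size. The forward carbonyl coupling must be intramolecular, which asks for slow addition and a flexible chain.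

**18 from 17 from 16.** The ring C aldehyde of 18 is drawn back to the dioxolane of 17, and the saturated bridge between ring D and ring B to the alkyne of 16. The alkyne is reduced before ring closure, not after: a linear diarylalkyne would hold the two formyl carbons apart, and alkynes are only partly compatible with low-valent titanium. The forward hydrogenation must spare the free formyl group on ring A.

**16 from 11 and 15.** The bond between ring D and the alkyne carbon is cut, giving aryl bromide 11 (rings C and D) and terminal alkyne 15 (rings A and B). This is the most convergent cut of the open chain, since each half already holds one diaryl ether and one of the two future bridge aldehydes. The reverse polarity would put a halide on the trioxygenated ring B, for which no simple building block exists. The forward reaction is the alkynylation of an unactivated aryl bromide.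

**15 from 13 and 14; 13 from 12.** The ether C–O bond on ring A of 15 is cut to phenol 13 and fluoroarene 14; the formyl group that later becomes a bridge carbon serves as the activating group. The ethynyl group of 13 is traced to the formyl group of commercial 12 by one-carbon homologation. Doing this before the etherification means that 15 never holds two aldehydes that would have to be distinguished.

**11 from 10; 10 from 3 and 4.** Compound 11 is the methyl ether of phenol 10. In 10 the two C–O bonds on neighbouring ring C carbons, C5–OAr and C4–OH, are cut together. This leads back to aryne 7, to phenoxide 5 (from phenol 4) and to an electrophilic oxygen source. Cutting only the ether bond would call for a copper coupling in the presence of the aryl bromide, and no substitution pathway exists for an unactivated meta position. Aryne 7 is drawn from iodo sulfonate 3 through its magnesiated form 6; after addition of 5 the arylmagnesium 8 is oxygenated by way of boronate 9. The forward step needs regioselective addition, exchange at iodine only, and capture of 7 by a weak oxygen nucleophile. To help the last point, 5 is planned in excess as its LiCl complex and 6 is added to it, so that the aryne is always formed in a surplus of phenoxide.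

**3 from 2 from 1.** The dioxolane of 3 is traced to the aldehyde of 2 and the sulfonate to the phenol of 5-iodovanillin 1. Compound 1 already carries OMe, O and I on three adjacent carbons with the formyl group para to the central oxygen. The forward steps are a sulfonylation and an acetalisation.

## Roads not taken

Alternative 1: The ether between ring C and ring D is cut last instead of first. The seco phenol A2 carries on ring D a fluorine ortho to a nitro group; mild carbonate base should close the macrocycle by intramolecular nucleophilic aromatic substitution to give nitro macrocycle A1. The nitro group is then erased by reduction, diazotisation and hydrodediazoniation before demethylation.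
- Merits: macrocyclic etherification of this kind is a proven way to close large diaryl ether rings; ether formation and ring closure coincide; no reaction type in it is untested.
- Weak points: ring D has no nitrogen in the target, so about three steps on the macrocycle are spent removing the activating group. A2 requires both bridges and the other ether to be in place, with one ring C hydroxyl free and two methylated, which makes a long linear sequence. The diazonium stage sits on an electron-rich tetraalkoxy cyclophane that can undergo azo coupling.
- Comparison: the key step of this road is safer than the aryne step of the chosen plan. The chosen plan is shorter, introduces no group that must be removed, and takes its risk in step 3 on simple material rather than late.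

Alternative 2: The outer hydroxyl of each catechol is cut, leading to dideoxy macrocycle A4, in which rings B and C are 2-aryloxyphenols with one free ortho carbon. The oxidant 2-iodoxybenzoic acid A5 should oxygenate each ring at that carbon to give bis(ortho-quinone) A3, and a mild reduction would give 21.
- Merits: the trioxygenated rings need not be carried; A4 comes from cheaper monophenol building blocks; the site of oxygenation is dictated because only one ortho carbon is free; the final Lewis acid demethylation could be avoided.
- Weak points: two oxidations must succeed on one molecule. Each quinone ring of A3 is an aryloxy-substituted ortho-quinone with a benzylic CH2 para to a carbonyl, so loss of aryloxide by addition–elimination and tautomerisation to a quinone methide both threaten. This happens at the end, on the most valuable material.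
- Comparison: this road has better protecting-group economy, and its key reaction type is known on simple phenols. The chosen plan sets every oxidation level at the start on a stable benzene ring and never forms a quinone.

Alternative 3: Ring D is built, not bought. Two C–C bonds of ring D are cut, leading to pyranone A7, itself derived from triacetic acid lactone A9 by O-arylation at C4 and alkylation of the 6-methyl group. Cycloaddition of phenyl vinyl sulfone A8 across C3 and C6 of A7, extrusion of the lactone bridge as gas and elimination of the sulfonyl group as sulfinate should aromatise to aldehyde A6, which holds the ring C to ring D ether and the bridge from ring D to ring B.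
- Merits: the meta relation on ring D follows from the 4,6-pattern of the pyranone; no aryl C–O bond is made at an unactivated carbon; the regiochemistry of the cycloaddition is irrelevant because the sulfone is lost.
- Weak points: 2-pyranones are reluctant dienes, so the cascade needs prolonged heating with a free aldehyde present. A7 takes several steps to make. After A6, debenzylation, the second etherification and the macrocyclisation are all still ahead.
- Comparison: every reaction class in this road is known and no organometallic step is needed. It is longer, and the chosen plan makes both C–O bonds on ring C in one flask at or below room temperature.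

Key step: step 3

Remark on the chemistry: the target is achiral and no compound of the route has a stereocentre; the alkene of 19 is expected as a mixture of geometric isomers, which step 11 removes. 3-Hydroxy-4,5-dimethoxybenzaldehyde 12 is taken to be commercially available.

## Route

Step 1
Reactants: 1 5-iodovanillin (4-hydroxy-3-iodo-5-methoxybenzaldehyde)
Product: 2 4-formyl-2-iodo-6-methoxyphenyl 4-chlorobenzenesulfonate
Conditions: 4-ClC6H4SO2Cl, Et3N, DMAP (cat.), CH2Cl2, 0 °C to rt
Reagents that add atoms: 4-chlorobenzenesulfonyl chloride, O=S(=O)(Cl)c1ccc(Cl)cc1
Why: Sulfonylation of a hindered but acidic phenol under nucleophilic catalysis by DMAP; the aldehyde is inert. The 4-chlorobenzenesulfonate is chosen because an ortho magnesium expels it near room temperature while iPrMgCl does not attack it at −78 °C.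

Step 2
Reactants: 2 4-formyl-2-iodo-6-methoxyphenyl 4-chlorobenzenesulfonate
Product: 3 4-(1,3-dioxolan-2-yl)-2-iodo-6-methoxyphenyl 4-chlorobenzenesulfonate
Conditions: ethylene glycol, pTsOH·H2O (cat.), toluene, reflux, Dean–Stark
Reagents that add atoms: ethylene glycol, OCCO
Why: Acid-catalysed acetalisation with azeotropic removal of water; aryl sulfonate and aryl iodide are stable to pTsOH. The dioxolane hides the aldehyde from the Grignard reagents of step 3.

Step 3
Reactants: 3 4-(1,3-dioxolan-2-yl)-2-iodo-6-methoxyphenyl 4-chlorobenzenesulfonate; 4 3-bromophenol
Product: 10 2-(3-bromophenoxy)-4-(1,3-dioxolan-2-yl)-6-methoxyphenol, via chloromagnesium 3-bromophenoxide 5 (not isolated), via magnesiated aryl sulfonate 6 (not isolated), via 3-methoxyaryne 7 (not isolated), via aryloxy arylmagnesium chloride 8 (not isolated), via dimethyl arylboronate 9 (not isolated)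
Conditions: 4 (2.5 equiv), iPrMgCl·LiCl, THF, 0 °C (gives 5); separately 3, iPrMgCl, THF, −78 °C (gives 6); 6 added slowly to 5, 0 °C to rt; B(OMe)3, −78 °C to rt; 30% aq H2O2, 0 °C to rt; aq NH4Cl
Reagents that add atoms: hydrogen peroxide, OO
Why: Proposed new method: iodine–magnesium exchange on 3 at −78 °C gives 6, which on warming expels the ortho sulfonate as its magnesium salt to give aryne 7; the inductively withdrawing OMe beside the triple bond polarises it so that phenoxide 5 attacks the remote carbon and the carbanion develops next to OMe, where induction and chelation of magnesium by the two flanking oxygens hold it as 8. B(OMe)3 then converts 8 into boronate 9, and peroxide triggers the 1,2-shift of the aryl group from boron to oxygen that gives phenol 10. The closest known reaction type is the addition of magnesium thiolates and amides to arynes made from 2-iodoaryl sulfonates by iodine–magnesium exchange, with electrophilic trapping of the resulting arylmagnesium; fluoride-induced O-arylation of phenols by arynes is also known but ends in protonation, and a phenoxide nucleophile combined with an oxygen electrophile has not been shown. Two C–O bonds are made on adjacent carbons, no ring is closed and no stereocentre is formed. Regioselectivity is needed and is secured by the 3-methoxy group of 7, the dioxolane two carbons away having little say. Exchange must occur at iodine only, which the low temperature and the far slower exchange of the electron-rich aryl bromide of 5 secure. Aryne 7 must be caught by the weakly nucleophilic phenoxide before it meets 6 or 8, for which 5 is used in excess as its LiCl complex and 6 is added slowly to it. The acetal and the aryl bromide should survive because the whole sequence, including the oxidation, stays basic.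

Step 4
Reactants: 10 2-(3-bromophenoxy)-4-(1,3-dioxolan-2-yl)-6-methoxyphenol
Product: 11 2-[3-(3-bromophenoxy)-4,5-dimethoxyphenyl]-1,3-dioxolane
Conditions: MeI, K2CO3, DMF, rt
Reagents that add atoms: iodomethane, CI
Why: Williamson O-methylation; the phenoxide is flanked by OMe and OAr but the small electrophile MeI reaches it readily in DMF. Acetal and aryl bromide are inert to carbonate.

Step 5
Reactants: 12 3-hydroxy-4,5-dimethoxybenzaldehyde
Product: 13 5-ethynyl-2,3-dimethoxyphenol
Conditions: dimethyl (1-diazo-2-oxopropyl)phosphonate, K2CO3 (3 equiv), MeOH, 0 °C to rt
Reagents that add atoms: dimethyl (1-diazo-2-oxopropyl)phosphonate, COP(=O)(OC)C(=[N+]=[N-])C(C)=O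
Why: Seyferth–Gilbert homologation with the Ohira–Bestmann reagent. The phenoxide formed under the conditions is meta to the formyl group and cannot deactivate it by resonance, so extra carbonate should suffice without protection.

Step 6
Reactants: 13 5-ethynyl-2,3-dimethoxyphenol; 14 4-fluorobenzaldehyde
Product: 15 4-(5-ethynyl-2,3-dimethoxyphenoxy)benzaldehyde
Conditions: K2CO3, DMF, 110 °C
Reagents that add atoms: none
Why: Nucleophilic aromatic substitution of the phenoxide on the para-formyl fluoroarene through a Meisenheimer intermediate. Carbonate is too weak a base to deprotonate the terminal alkyne, which passes unchanged.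

Step 7
Reactants: 11 2-[3-(3-bromophenoxy)-4,5-dimethoxyphenyl]-1,3-dioxolane; 15 4-(5-ethynyl-2,3-dimethoxyphenoxy)benzaldehyde
Product: 16 4-[5-[2-[3-[5-(1,3-dioxolan-2-yl)-2,3-dimethoxyphenoxy]phenyl]ethynyl]-2,3-dimethoxyphenoxy]benzaldehyde
Conditions: Pd(PPh3)2Cl2 (cat.), CuI (cat.), Et3N, DMF, 80 °C, degassed
Reagents that add atoms: none
Why: Sonogashira coupling: zerovalent palladium inserts into the unhindered aryl bromide, the copper acetylide transmetalates and reductive elimination forms the aryl–alkyne bond. Aldehyde, acetal and ethers are spectators, and exclusion of oxygen suppresses alkyne homocoupling.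

Step 8
Reactants: 16 4-[5-[2-[3-[5-(1,3-dioxolan-2-yl)-2,3-dimethoxyphenoxy]phenyl]ethynyl]-2,3-dimethoxyphenoxy]benzaldehyde
Product: 17 4-[5-[2-[3-[5-(1,3-dioxolan-2-yl)-2,3-dimethoxyphenoxy]phenyl]ethyl]-2,3-dimethoxyphenoxy]benzaldehyde
Conditions: H2 (1 atm), 10% Pd/C, Ph2S (cat.), EtOAc, rt
Reagents that add atoms: none
Why: Heterogeneous hydrogenation of the diarylalkyne to the bibenzyl; sulfide-poisoned Pd/C reduces C–C multiple bonds but not aromatic aldehydes, so the formyl group on ring A should stay. The reduction precedes ring closure because the linear alkyne would hold the two carbonyl carbons apart.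

Step 9
Reactants: 17 4-[5-[2-[3-[5-(1,3-dioxolan-2-yl)-2,3-dimethoxyphenoxy]phenyl]ethyl]-2,3-dimethoxyphenoxy]benzaldehyde
Product: 18 3-[3-[2-[3-(4-formylphenoxy)-4,5-dimethoxyphenyl]ethyl]phenoxy]-4,5-dimethoxybenzaldehyde
Conditions: 2 M aq HCl, THF, rt
Reagents that add atoms: water, O
Why: Acid-catalysed hydrolysis of the dioxolane; methyl and diaryl ethers are stable to dilute acid.

Step 10
Reactants: 18 3-[3-[2-[3-(4-formylphenoxy)-4,5-dimethoxyphenyl]ethyl]phenoxy]-4,5-dimethoxybenzaldehyde
Product: 19 macrocyclic stilbene, the tetramethyl ether of the 19-membered ring with CH=CH between ring A and ring C and CH2CH2 between ring D and ring B (mixture of alkene isomers)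
Conditions: TiCl4, Zn, pyridine, THF, reflux; 18 added by syringe pump (high dilution)
Reagents that add atoms: none
Why: Intramolecular McMurry coupling: low-valent titanium couples the two aryl aldehydes to a titanium pinacolate and deoxygenates it to the alkene. Slow addition keeps the concentration low enough for ring closure to outrun oligomerisation; this kind of closure is established for macrocyclic bis(bibenzyl) stilbenes, and the alkene geometry is of no consequence.

Step 11
Reactants: 19 macrocyclic stilbene (mixture of alkene isomers)
Product: 20 tetramethyl ether of the target, the 19-membered ring with rings B and C as 3-aryloxy-4,5-dimethoxyphenyl units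
Conditions: H2 (1 atm), 10% Pd/C, EtOAc, rt
Reagents that add atoms: none
Why: Catalytic hydrogenation of the stilbene; both alkene isomers converge on one product and no hydrogenolysable group is present.

Step 12
Reactants: 20 tetramethyl ether of the target
Product: 21 target macrocycle, the 19-membered bis(catechol) cyclophane (rings B and C as 5-alkyl-3-aryloxybenzene-1,2-diols)
Conditions: BBr3 (excess), CH2Cl2, −78 °C to rt; then H2O, under argon
Reagents that add atoms: none
Why: Lewis acid cleavage of aryl methyl ethers: bromide attacks the methyl group of each boron-complexed ether. Diaryl ethers offer no sp3 carbon for attack and remain, and the acidic, air-free work-up protects the catechols.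

## Compound list

1 | 5-iodovanillin (4-hydroxy-3-iodo-5-methoxybenzaldehyde) | COc1cc(C=O)cc(I)c1O | starting material
2 | 4-formyl-2-iodo-6-methoxyphenyl 4-chlorobenzenesulfonate | COc1cc(C=O)cc(I)c1OS(=O)(=O)c1ccc(Cl)cc1 | intermediate
3 | 4-(1,3-dioxolan-2-yl)-2-iodo-6-methoxyphenyl 4-chlorobenzenesulfonate | COc1cc(cc(I)c1OS(=O)(=O)c1ccc(Cl)cc1)C1OCCO1 | intermediate
4 | 3-bromophenol | Oc1cccc(Br)c1 | starting material
5 | chloromagnesium 3-bromophenoxide (used as its LiCl complex; not isolated) | Cl[Mg]Oc1cccc(Br)c1 | intermediate
6 | [2-(4-chlorophenyl)sulfonyloxy-5-(1,3-dioxolan-2-yl)-3-methoxyphenyl]magnesium chloride (not isolated) | COc1cc(cc([Mg]Cl)c1OS(=O)(=O)c1ccc(Cl)cc1)C1OCCO1 | intermediate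
7 | 2-(3,4-didehydro-5-methoxyphenyl)-1,3-dioxolane, the 3-methoxyaryne (not isolated) | COC1=CC(C2OCCO2)=CC#C1 | intermediate
8 | [2-(3-bromophenoxy)-4-(1,3-dioxolan-2-yl)-6-methoxyphenyl]magnesium chloride (not isolated) | COc1cc(cc(Oc2cccc(Br)c2)c1[Mg]Cl)C1OCCO1 | intermediate
9 | dimethyl [2-(3-bromophenoxy)-4-(1,3-dioxolan-2-yl)-6-methoxyphenyl]boronate (not isolated) | COc1cc(cc(Oc2cccc(Br)c2)c1B(OC)OC)C1OCCO1 | intermediate
10 | 2-(3-bromophenoxy)-4-(1,3-dioxolan-2-yl)-6-methoxyphenol | COc1cc(cc(Oc2cccc(Br)c2)c1O)C1OCCO1 | intermediate
11 | 2-[3-(3-bromophenoxy)-4,5-dimethoxyphenyl]-1,3-dioxolane | COc1cc(cc(Oc2cccc(Br)c2)c1OC)C1OCCO1 | intermediate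
12 | 3-hydroxy-4,5-dimethoxybenzaldehyde | COc1cc(C=O)cc(O)c1OC | starting material
13 | 5-ethynyl-2,3-dimethoxyphenol | COc1cc(C#C)cc(O)c1OC | intermediate
14 | 4-fluorobenzaldehyde | O=Cc1ccc(F)cc1 | starting material
15 | 4-(5-ethynyl-2,3-dimethoxyphenoxy)benzaldehyde | COc1cc(C#C)cc(Oc2ccc(C=O)cc2)c1OC | intermediate
16 | 4-[5-[2-[3-[5-(1,3-dioxolan-2-yl)-2,3-dimethoxyphenoxy]phenyl]ethynyl]-2,3-dimethoxyphenoxy]benzaldehyde | COc1cc(cc(Oc2cccc(c2)C#Cc2cc(OC)c(OC)c(c2)Oc2ccc(C=O)cc2)c1OC)C1OCCO1 | intermediate
17 | 4-[5-[2-[3-[5-(1,3-dioxolan-2-yl)-2,3-dimethoxyphenoxy]phenyl]ethyl]-2,3-dimethoxyphenoxy]benzaldehyde | COc1cc(cc(Oc2cccc(c2)CCc2cc(OC)c(OC)c(c2)Oc2ccc(C=O)cc2)c1OC)C1OCCO1 | intermediate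
18 | 3-[3-[2-[3-(4-formylphenoxy)-4,5-dimethoxyphenyl]ethyl]phenoxy]-4,5-dimethoxybenzaldehyde | COc1cc(C=O)cc(Oc2cccc(c2)CCc2cc(OC)c(OC)c(c2)Oc2ccc(C=O)cc2)c1OC | intermediate
19 | macrocyclic stilbene, tetramethyl ether, CH=CH between ring A and ring C (mixture of alkene isomers, geometry left undefined) | COc1cc2cc(c1OC)Oc1ccc(cc1)C=Cc1cc(OC)c(OC)c(c1)Oc1cccc(c1)CC2 | intermediate
20 | tetramethyl ether of the target macrocycle | COc1cc2cc(c1OC)Oc1ccc(cc1)CCc1cc(OC)c(OC)c(c1)Oc1cccc(c1)CC2 | intermediate
21 | target macrocycle CNP0511668.0 | Oc1cc2cc(c1O)Oc1ccc(cc1)CCc1cc(O)c(O)c(c1)Oc1cccc(c1)CC2 | target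

## Step count and risks

Total: 12 steps. Longest linear sequence: 10 steps (steps 1 to 4 and 7 to 12 from 5-iodovanillin); the branch from 12 contributes steps 5 and 6.

**Step 3 (key step, new method).** The most likely failure is that aryne 7 is consumed by carbon nucleophiles present in the flask (6, 8 or traces of iPrMgCl) faster than by the aggregated magnesium phenoxide, so that arylation and oligomerisation replace C–O bond formation. A second risk is protonation of 8 before oxygenation, which would give the deoxy diaryl ether. The fallback uses known chemistry and sets out from 12. Chan–Lam coupling of the phenol of 12 with 3-bromophenylboronic acid (Cu(OAc)2, pyridine, 4 Å molecular sieves, CH2Cl2, air, rt) should give 3-(3-bromophenoxy)-4,5-dimethoxybenzaldehyde F1; divalent copper at room temperature does not insert into the aryl bromide. Acetalisation of F1 (ethylene glycol, pTsOH, toluene, reflux) returns to the route at 11. This fallback is shorter than steps 1 to 4; its own weakness is the usually sluggish coupling of an ortho-substituted phenol, which needs excess boronic acid.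

**Step 5.** The phenoxide aldehyde may react slowly, so that methanolysis of the diazophosphonate outpaces the homologation and conversion stays incomplete. The fallback sets out from 12 and reverses the order of events. Nucleophilic aromatic substitution on 4-fluorobenzonitrile (K2CO3, DMF, 100 °C) should give 4-(5-formyl-2,3-dimethoxyphenoxy)benzonitrile F2. Ohira–Bestmann homologation of its single, non-phenolic aldehyde gives 4-(5-ethynyl-2,3-dimethoxyphenoxy)benzonitrile F3. Reduction of the nitrile with DIBAL-H (toluene, −78 °C, aqueous acid work-up) returns to the route at 15. This also removes the terminal alkyne from the hot basic conditions of step 6.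

**Step 8.** Over-reduction of the ring A formyl group to the benzylic alcohol, or stalling at the stilbene stage on the poisoned catalyst, would erode the material balance. The fallback sets out from 15, whose aldehyde is masked first (ethylene glycol, pTsOH, toluene, reflux) as 2-[4-(5-ethynyl-2,3-dimethoxyphenoxy)phenyl]-1,3-dioxolane F4. Sonogashira coupling of F4 with 11 gives the bis(dioxolane) diarylalkyne F5, and hydrogenation over unpoisoned Pd/C gives the bis(dioxolane) bibenzyl F6. Hydrolysis of both acetals (aq HCl, THF) returns to the route at 18.

**Step 10.** Intermolecular coupling to oligomers, or arrest at the pinacol stage, may compete with closure of the 19-membered ring. The fallback replaces the reductive coupling by an intramolecular Wittig reaction and sets out from 17, where the two carbonyl carbons are still differentiated. NaBH4 (MeOH, 0 °C) reduces the free aldehyde to benzylic alcohol F7. PPh3·HBr in slight excess (MeCN, reflux) turns the benzylic hydroxyl into a triphenylphosphonium group, and the water formed in this substitution, with the acid still present, hydrolyses the dioxolane in the same flask to give phosphonium aldehyde F8. NaOMe in CH2Cl2 at high dilution closes the ring and returns to the route at 19.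

## Further compounds

F1 | step 3 | 3-(3-bromophenoxy)-4,5-dimethoxybenzaldehyde | COc1cc(C=O)cc(Oc2cccc(Br)c2)c1OC
F2 | step 5 | 4-(5-formyl-2,3-dimethoxyphenoxy)benzonitrile | COc1cc(C=O)cc(Oc2ccc(C#N)cc2)c1OC
F3 | step 5 | 4-(5-ethynyl-2,3-dimethoxyphenoxy)benzonitrile | COc1cc(C#C)cc(Oc2ccc(C#N)cc2)c1OC
F4 | step 8 | 2-[4-(5-ethynyl-2,3-dimethoxyphenoxy)phenyl]-1,3-dioxolane | COc1cc(C#C)cc(Oc2ccc(cc2)C2OCCO2)c1OC
F5 | step 8 | 2-[4-[5-[2-[3-[5-(1,3-dioxolan-2-yl)-2,3-dimethoxyphenoxy]phenyl]ethynyl]-2,3-dimethoxyphenoxy]phenyl]-1,3-dioxolane | COc1cc(cc(Oc2cccc(c2)C#Cc2cc(OC)c(OC)c(c2)Oc2ccc(cc2)C2OCCO2)c1OC)C1OCCO1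
F6 | step 8 | 2-[4-[5-[2-[3-[5-(1,3-dioxolan-2-yl)-2,3-dimethoxyphenoxy]phenyl]ethyl]-2,3-dimethoxyphenoxy]phenyl]-1,3-dioxolane | COc1cc(cc(Oc2cccc(c2)CCc2cc(OC)c(OC)c(c2)Oc2ccc(cc2)C2OCCO2)c1OC)C1OCCO1
F7 | step 10 | [4-[5-[2-[3-[5-(1,3-dioxolan-2-yl)-2,3-dimethoxyphenoxy]phenyl]ethyl]-2,3-dimethoxyphenoxy]phenyl]methanol | COc1cc(cc(Oc2cccc(c2)CCc2cc(OC)c(OC)c(c2)Oc2ccc(CO)cc2)c1OC)C1OCCO1
F8 | step 10 | [4-[5-[2-[3-(5-formyl-2,3-dimethoxyphenoxy)phenyl]ethyl]-2,3-dimethoxyphenoxy]benzyl]triphenylphosphonium bromide | COc1cc(C=O)cc(Oc2cccc(c2)CCc2cc(OC)c(OC)c(c2)Oc2ccc(C[P+](c3ccccc3)(c3ccccc3)c3ccccc3)cc2)c1OC.[Br-]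
A1 | alternative 1 | tetra-O-methyl 19-membered macrocycle with a nitro group on ring D ortho to the ether oxygen | COc1cc2cc(c1OC)Oc1ccc(cc1)CCc1cc(OC)c(OC)c(c1)Oc1cc(ccc1[N+](=O)[O-])CC2
A2 | alternative 1 | 5-[2-[4-[5-[2-(3-fluoro-4-nitrophenyl)ethyl]-2,3-dimethoxyphenoxy]phenyl]ethyl]-2,3-dimethoxyphenol | COc1cc(CCc2ccc([N+](=O)[O-])c(F)c2)cc(Oc2ccc(CCc3cc(O)c(OC)c(OC)c3)cc2)c1OC
A3 | alternative 2 | macrocyclic bis(ortho-quinone) | O=C1C=C2C=C(C1=O)Oc1ccc(cc1)CCC1=CC(=O)C(=O)C(=C1)Oc1cccc(c1)CC2
A4 | alternative 2 | dideoxy macrocycle, the target without the outer hydroxyl of ring B and of ring C | Oc1ccc2cc1Oc1ccc(cc1)CCc1ccc(O)c(c1)Oc1cccc(c1)CC2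
A5 | alternative 2 | 2-iodoxybenzoic acid | OI1(=O)OC(=O)c2ccccc12
A6 | alternative 3 | 3-[3-[2-(3-benzyloxy-4,5-dimethoxyphenyl)ethyl]phenoxy]-4,5-dimethoxybenzaldehyde | O=Cc1cc(OC)c(OC)c(c1)Oc1cccc(c1)CCc1cc(OC)c(OC)c(OCc2ccccc2)c1
A7 | alternative 3 | 3-[[6-[2-(3-benzyloxy-4,5-dimethoxyphenyl)ethyl]-2-oxo-2H-pyran-4-yl]oxy]-4,5-dimethoxybenzaldehyde | O=C1C=C(Oc2cc(C=O)cc(OC)c2OC)C=C(CCc2cc(OC)c(OC)c(OCc3ccccc3)c2)O1
A8 | alternative 3 | phenyl vinyl sulfone | C=CS(=O)(=O)c1ccccc1
A9 | alternative 3 | triacetic acid lactone (4-hydroxy-6-methyl-2H-pyran-2-one) | CC1=CC(O)=CC(=O)O1
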